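**Assumption:** the target, 1-(5-decylpyridin-3-yl)decan-1-one, has no stereocentre, so "single enantiomer" is taken to mean the one achiral compound; there is no configuration to set.

## Retrosynthetic overview

1. Target 9 ⇐ dehydrogenation of C-acyl dihydropyridine 8 ⇐ photochemical 1,3 N→C acyl shift in N-decanoyl-1,4-dihydropyridine 6 (forms the ring C5–C(=O) bond; proposed new step).
2. 6 ⇐ 3-decylpyridine 3 + decanoyl chloride 4 (N-acylation, then copper hydride 1,4-reduction).
3. 3 ⇐ 3-bromopyridine 1 + decylmagnesium bromide 2 (Kumada coupling; forms the ring C3–CH2 bond).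
4. No ring is formed: the pyridine ring is bought intact, dearomatised once and rearomatised in the last step.

## Route

Step 1
Reactants: 1 3-bromopyridine; 2 decylmagnesium bromide
Product: 3 3-decylpyridine
Conditions: NiCl2(dppp) (2 mol%; dppp = 1,3-bis(diphenylphosphino)propane), THF/Et2O, 0 °C to reflux; aq. NH4Cl work-up
Reagents that add atoms: decylmagnesium bromide, CCCCCCCCCC[Mg]Br
Why: Kumada–Corriu cross-coupling; 3-bromopyridine adds readily to nickel, and the chelating dppp ligand makes reductive elimination of the primary alkyl group faster than β-hydride elimination.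

Step 2
Reactants: 3 3-decylpyridine; 4 decanoyl chloride
Product: 6 1-decanoyl-3-decyl-1,4-dihydropyridine, via 1-decanoyl-3-decylpyridinium chloride 5 (not isolated)
Conditions: 4, THF, −20 °C, 30 min; then cannulated into copper hydride from LiAlH(O-t-Bu)3/CuBr, THF, −78 to −40 °C; used promptly under argon
Reagents that add atoms: decanoyl chloride, CCCCCCCCCC(=O)Cl
Why: N-acylation activates the ring, and the soft copper hydride delivers hydride to C4 (1,4-reduction of a 1-acylpyridinium salt, a known reaction type), giving the N-acyl-1,4-dihydropyridine; no stereocentre is formed.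

Step 3
Reactants: 6 1-decanoyl-3-decyl-1,4-dihydropyridine
Product: 9 1-(5-decylpyridin-3-yl)decan-1-one, via C-acyl imine tautomer 7 (not isolated), via C-acyl dihydropyridine 8 (not isolated)
Conditions: hν (254 nm, quartz), argon-sparged MeCN (0.01 M), 20 °C; then DDQ (1.1 equiv), 0 °C to rt
Reagents that add atoms: none
Why: Proposed new method: an aza-photo-Fries 1,3 N→C acyl shift on a 1-acyl-1,4-dihydropyridine, used as a traceless meta-acylation of the pyridine; excitation of the cross-conjugated bis-enamide chromophore of 6 (about 250–270 nm) cleaves the N–C(=O) bond to a solvent-caged decanoyl radical and a 3-azapentadienyl radical with spin density on N, C3 and C5; recombination at the unsubstituted C5 gives imine 7 (transient, racemic), whose C–H between C=O and C=N tautomerises at once to the vinylogous amide 8, a thermodynamic sink; recombination at the decyl-bearing C3 gives a quaternary acyl imine that cannot tautomerise and should be returned to the radical pair by the same photochemical 1,3-shift, so material funnels to 8; DDQ then removes two hydrogens to give the aromatic ketone 9; the closest known reaction types are the photo-Fries 1,3-acyl shift of enamides, N-acylpyrroles, N-acylindoles and anilides, with Lewis-acid β-acylation of 1-acyl-1,4-dihydropyridines as the polar relative.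

## Compound list

1 | 3-bromopyridine | Brc1cccnc1 | starting material
2 | decylmagnesium bromide | CCCCCCCCCC[Mg]Br | starting material
3 | 3-decylpyridine | CCCCCCCCCCc1cccnc1 | intermediate
4 | decanoyl chloride | CCCCCCCCCC(=O)Cl | starting material
5 | 1-decanoyl-3-decylpyridin-1-ium chloride | CCCCCCCCCC(=O)[n+]1cccc(CCCCCCCCCC)c1.[Cl-] | intermediate (not isolated)
6 | 1-decanoyl-3-decyl-1,4-dihydropyridine, i.e. 1-(3-decylpyridin-1(4H)-yl)decan-1-one | CCCCCCCCCC(=O)N1C=CCC(CCCCCCCCCC)=C1 | intermediate
7 | 1-(5-decyl-3,4-dihydropyridin-3-yl)decan-1-one (racemic, transient) | CCCCCCCCCC(=O)C1C=NC=C(CCCCCCCCCC)C1 | intermediate (not isolated)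
8 | 1-(5-decyl-1,4-dihydropyridin-3-yl)decan-1-one | CCCCCCCCCC(=O)C1=CNC=C(CCCCCCCCCC)C1 | intermediate (not isolated)
9 | 1-(5-decylpyridin-3-yl)decan-1-one | CCCCCCCCCCc1cncc(C(=O)CCCCCCCCC)c1 | target

## Step count and risk

Total step count: 3. Longest linear sequence: 3 steps (1 → 3 → 6 → 9).

The three steps most likely to fail, most risky first:

**Step 3 (proposed new step).** Risks are escape of the radical pair from the cage (giving back 3-decylpyridine 3 plus decanal), recombination at C3 that does not revert, and secondary photolysis of 8. The fallback uses known chemistry; it sets out from 3-decylpyridine 3 and comes back to the route at target 9. Sterically controlled iridium-catalysed C–H borylation ([Ir(OMe)(cod)]2, 4,4'-di-tert-butyl-2,2'-bipyridine, B2pin2, MTBE, 80 °C) puts boron at C5, the only ring C–H that is neither next to nitrogen nor next to the decyl group, giving 3-decyl-5-(4,4,5,5-tetramethyl-1,3,2-dioxaborolan-2-yl)pyridine F3. An acylative Suzuki–Miyaura coupling of this boronate with decanoyl chloride 4 (Pd(PPh3)4, anhydrous Cs2CO3, toluene, 100 °C) then gives 9.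

**Step 2.** The risk is hydride attack at the acyl carbonyl or at C2/C6 instead of C4, since the alkanoylpyridinium salt is less robust than a carbamate-type salt. The fallback sets out from 3-decylpyridine 3 and comes back at 6. A [Ru(p-cymene)Cl2]2-catalysed 1,4-selective hydroboration with pinacolborane (neat or THF, 50 °C) gives 3-decyl-1-(4,4,5,5-tetramethyl-1,3,2-dioxaborolan-2-yl)-1,4-dihydropyridine F2. After removal of volatiles, B–N to acyl–N exchange with decanoyl chloride 4 (THF, 0 °C) gives 6, so the acyl electrophile never meets a hydride.

**Step 1.** Risks are homocoupling or reduction of the Grignard reagent and catalyst poisoning by the pyridine nitrogen. The fallback sets out from 3-bromopyridine 1 and comes back at 3. Sonogashira coupling with 1-decyne (PdCl2(PPh3)2, CuI (copper monoiodide), Et3N, 60 °C) gives 3-(dec-1-yn-1-yl)pyridine F1, and full hydrogenation of the alkyne (H2, Pd/C, EtOH, rt) gives 3.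

## Further compounds

F1 | step 1 | 3-(dec-1-yn-1-yl)pyridine | CCCCCCCCC#Cc1cccnc1
F2 | step 2 | 3-decyl-1-(4,4,5,5-tetramethyl-1,3,2-dioxaborolan-2-yl)-1,4-dihydropyridine | CCCCCCCCCCC1=CN(B2OC(C)(C)C(C)(C)O2)C=CC1
F3 | step 3 | 3-decyl-5-(4,4,5,5-tetramethyl-1,3,2-dioxaborolan-2-yl)pyridine | CCCCCCCCCCc1cncc(B2OC(C)(C)C(C)(C)O2)c1
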